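**Retrosynthetic overview**

- Numbering: ring A has C1 (bearing the hydroxymethyl carbon C7), C2 (bridging CH2), C3 (Br), C4 and C5 (OH), C6 (H); ring B is the 3-bromo-4,5-dihydroxyphenyl group.
- The strategy rests on C7 sitting on C1 of ring A, ortho to the bridging carbon on C2 and para to the C4 oxygen. C7 and the bridging carbon can therefore be tied together as a 3-arylphthalide whose carbonyl carbon comes from CO.
- The C1–C7 and C7–O bonds are cut back to an ortho-iodo diarylmethanol and CO (palladium-catalysed carbonylative lactonisation). The carbinol is cut at the bridging carbon–ring B bond into a ring A aldehyde and a ring B Grignard reagent.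
- The C1 iodine is placed by iodination para to the free phenol of 2-bromoisovanillin, whose two ortho positions are blocked by Br and OMe.
- Both benzene rings are bought. The only ring formed is the lactone (step 6); it is opened reductively in step 7, then the four methyl ethers are cleaved and the acid is reduced to C7–OH.

Key step: step 6

Remark on the chemistry: the target is achiral. The benzhydrylic stereocentre of the carbinol and of the phthalide is carried as the racemate and is erased when the lactone is opened.

**Route**

Step 1
Reactants: 1 2-bromoisovanillin (2-bromo-3-hydroxy-4-methoxybenzaldehyde)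
Product: 2 2-bromo-3-hydroxy-6-iodo-4-methoxybenzaldehyde
Conditions: N-iodosuccinimide, CF3CO2H (cat.), MeCN, 0 °C → rt
Reagents that add atoms: N-iodosuccinimide, O=C1CCC(=O)N1I
Why: Electrophilic aromatic iodination; the free phenol is a stronger director than the methoxy group and, with both of its ortho positions occupied by Br and OMe, should send iodine to its para position (next to the formyl group), which becomes C1 of ring A.

Step 2
Reactants: 2 2-bromo-3-hydroxy-6-iodo-4-methoxybenzaldehyde
Product: 3 2-bromo-6-iodo-3,4-dimethoxybenzaldehyde
Conditions: MeI, K2CO3, DMF, rt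
Reagents that add atoms: iodomethane, CI
Why: Williamson O-methylation of the phenoxide (SN2 at MeI); the aldehyde and both aryl halides are inert to these conditions.

Step 3
Reactants: 4 4-iodo-2-methoxyphenol
Product: 5 2-bromo-4-iodo-6-methoxyphenol
Conditions: N-bromosuccinimide, i-Pr2NH (cat.), CH2Cl2, 0 °C
Reagents that add atoms: N-bromosuccinimide, O=C1CCC(=O)N1Br
Why: Amine-catalysed ortho-bromination of a phenol (electrophilic aromatic substitution); the para position carries iodine and one ortho position carries OMe, so only the remaining ortho carbon is open, and the cold, non-acidic conditions should disfavour ipso attack at the C–I carbon.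

Step 4
Reactants: 5 2-bromo-4-iodo-6-methoxyphenol
Product: 6 1-bromo-5-iodo-2,3-dimethoxybenzene
Conditions: MeI, K2CO3, DMF, rt
Reagents that add atoms: iodomethane, CI
Why: Williamson O-methylation of the hindered but acidic phenol; the aryl halides do not react.

Step 5
Reactants: 6 1-bromo-5-iodo-2,3-dimethoxybenzene; 3 2-bromo-6-iodo-3,4-dimethoxybenzaldehyde
Product: 8 (2-bromo-6-iodo-3,4-dimethoxyphenyl)(3-bromo-4,5-dimethoxyphenyl)methanol (racemic), via (3-bromo-4,5-dimethoxyphenyl)magnesium chloride 7 (not isolated)
Conditions: 6, i-PrMgCl·LiCl (0.95 equiv to 6), THF, −20 °C; then 3, −40 → 0 °C; aq. NH4Cl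
Reagents that add atoms: isopropylmagnesium chloride, CC(C)[Mg]Cl (its MgCl is held by intermediate 7 only; none of its atoms other than hydrogen remains in 8)
Why: Iodine–magnesium exchange is much faster at C–I than at C–Br, and the resulting aryl Grignard reagent should add to the aldehyde (1,2-addition) faster than it exchanges with the aryl iodide of 3; the new carbinol stereocentre is formed racemic and needs no control.

Step 6
Reactants: 8 (2-bromo-6-iodo-3,4-dimethoxyphenyl)(3-bromo-4,5-dimethoxyphenyl)methanol (racemic); 9 carbon monoxide
Product: 10 4-bromo-3-(3-bromo-4,5-dimethoxyphenyl)-5,6-dimethoxyisobenzofuran-1(3H)-one (racemic)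
Conditions: Pd(OAc)2 (5 mol %), PPh3 (20 mol %), K2CO3 (2 equiv), CO (1 atm), DMF, 70 °C
Reagents that add atoms: carbon monoxide (compound 9), [C-]#[O+]
Why: Zerovalent palladium, formed in situ from Pd(OAc)2 and PPh3, should add oxidatively to the C1–I bond of ring A, CO should insert to give a divalent acylpalladium iodide, and the neighbouring benzhydryl alkoxide (formed with K2CO3) should attack the acyl carbon, releasing the lactone and zerovalent palladium. The closest known reaction type is the palladium-catalysed cyclocarbonylation of 2-halobenzyl alcohols to phthalides. The five-membered lactone closes by a 5-exo-trig acyl substitution (equivalently, C–O reductive elimination from a six-membered acyl(alkoxo)palladacycle), which forms the C1–C7 and C7–O bonds. No stereocentre is created; the benzhydrylic carbon keeps the racemic configuration from step 5. The step needs oxidative addition at C–I in the presence of two aryl C–Br bonds, which the far higher reactivity of aryl iodides toward a PPh3-ligated catalyst at 70 °C under CO should secure, the ring A bromide being shielded further by its two ortho substituents; the position of C7 is fixed by the iodine. The CO atmosphere should also let acyl formation outrun β-hydride elimination from the palladium alkoxide and C–H arylation of ring B.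

Step 7
Reactants: 10 4-bromo-3-(3-bromo-4,5-dimethoxyphenyl)-5,6-dimethoxyisobenzofuran-1(3H)-one (racemic)
Product: 11 3-bromo-2-(3-bromo-4,5-dimethoxybenzyl)-4,5-dimethoxybenzoic acid
Conditions: Et3SiH (5 equiv), CF3CO2H, 25 → 60 °C
Reagents that add atoms: none
Why: Ionic hydrogenation; CF3CO2H protonates the lactone and ionises its doubly benzylic C–O bond to a diarylmethyl cation stabilised by the para-methoxy groups, which Et3SiH traps irreversibly by hydride transfer, so the stereocentre disappears while the aryl bromides, methyl ethers and carboxylic acid are untouched.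

Step 8
Reactants: 11 3-bromo-2-(3-bromo-4,5-dimethoxybenzyl)-4,5-dimethoxybenzoic acid
Product: 12 3-bromo-2-(3-bromo-4,5-dihydroxybenzyl)-4,5-dihydroxybenzoic acid
Conditions: BBr3 (8 equiv), CH2Cl2, −78 °C → rt; then H2O, 0 °C
Reagents that add atoms: none
Why: Lewis-acid cleavage of aryl methyl ethers (boron coordination, then SN2 attack of bromide at methyl); it is done at the acid stage because no benzylic leaving group is present that BBr3 could ionise toward Friedel–Crafts closure onto ring B.

Step 9
Reactants: 12 3-bromo-2-(3-bromo-4,5-dihydroxybenzyl)-4,5-dihydroxybenzoic acid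
Product: 13 5-hydroxyisoavrainvilleol (3-bromo-4-[(3-bromo-4,5-dihydroxyphenyl)methyl]-5-(hydroxymethyl)benzene-1,2-diol)
Conditions: BH3·SMe2 (6 equiv), THF, 0 → 45 °C; MeOH quench, evaporation from MeOH, neutral work-up
Reagents that add atoms: none
Why: Borane reduces a carboxylic acid chemoselectively through its acyloxyborane; the phenols only consume hydride as aryloxyboranes that methanol releases again, the aryl bromides are inert, and the neutral work-up should keep the para-hydroxybenzylic alcohol from ionising.

**Compound list**

1 | 2-bromoisovanillin (2-bromo-3-hydroxy-4-methoxybenzaldehyde) | COc1ccc(C=O)c(Br)c1O | starting material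
2 | 2-bromo-3-hydroxy-6-iodo-4-methoxybenzaldehyde | COc1cc(I)c(C=O)c(Br)c1O | intermediate
3 | 2-bromo-6-iodo-3,4-dimethoxybenzaldehyde | COc1cc(I)c(C=O)c(Br)c1OC | intermediate
4 | 4-iodo-2-methoxyphenol | COc1cc(I)ccc1O | starting material
5 | 2-bromo-4-iodo-6-methoxyphenol | COc1cc(I)cc(Br)c1O | intermediate
6 | 1-bromo-5-iodo-2,3-dimethoxybenzene | COc1cc(I)cc(Br)c1OC | intermediate
7 | (3-bromo-4,5-dimethoxyphenyl)magnesium chloride (as its LiCl complex, not isolated) | COc1cc([Mg]Cl)cc(Br)c1OC | intermediate
8 | (2-bromo-6-iodo-3,4-dimethoxyphenyl)(3-bromo-4,5-dimethoxyphenyl)methanol (racemic) | COc1cc(I)c(C(O)c2cc(Br)c(OC)c(OC)c2)c(Br)c1OC | intermediate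
9 | carbon monoxide | [C-]#[O+] | starting material
10 | 4-bromo-3-(3-bromo-4,5-dimethoxyphenyl)-5,6-dimethoxyisobenzofuran-1(3H)-one (racemic) | COc1cc2c(c(Br)c1OC)C(c1cc(Br)c(OC)c(OC)c1)OC2=O | intermediate
11 | 3-bromo-2-(3-bromo-4,5-dimethoxybenzyl)-4,5-dimethoxybenzoic acid | COc1cc(C(=O)O)c(Cc2cc(Br)c(OC)c(OC)c2)c(Br)c1OC | intermediate
12 | 3-bromo-2-(3-bromo-4,5-dihydroxybenzyl)-4,5-dihydroxybenzoic acid | OC(=O)c1cc(O)c(O)c(Br)c1Cc1cc(O)c(O)c(Br)c1 | intermediate
13 | 5-hydroxyisoavrainvilleol | OCc1cc(O)c(O)c(Br)c1Cc1cc(O)c(O)c(Br)c1 | target

**Step count**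

Total: 9 steps. Longest linear sequence: 7 steps (steps 1, 2, 5, 6, 7, 8, 9; the ring B branch through steps 3, 4, 5 is equally long).

**Steps most likely to fail, with fallbacks**

Step 6. Oxidative addition may also occur at an aryl C–Br bond, or the palladium alkoxide may undergo β-hydride elimination and oxidise the carbinol before CO inserts at the hindered ring A position. The fallback replaces catalysis by a stoichiometric carboxylation and sets out from carbinol 8. Two equivalents of i-PrMgCl·LiCl in THF at −20 °C should first deprotonate the hydroxyl and then exchange iodine for magnesium, giving the chloromagnesium aryl alkoxide F1. Dry CO2 and then aqueous HCl should give 3-bromo-2-[(3-bromo-4,5-dimethoxyphenyl)(hydroxy)methyl]-4,5-dimethoxybenzoic acid F2. This hydroxy acid should lactonise on acidification (or on warming with catalytic TsOH in toluene), and the route is rejoined at phthalide 10.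

Step 7. Ionisation of the lactone C–O bond may be slow, because the cation is only moderately stabilised and the carboxyl group can reclose faster than the silane delivers hydride, so the reduction may stall. The fallback sets out from phthalide 10 and changes both the order and the mechanism. BBr3 in CH2Cl2 should first give 4-bromo-3-(3-bromo-4,5-dihydroxyphenyl)-5,6-dihydroxyisobenzofuran-1(3H)-one F3. In degassed aqueous NaOH the ring B phenoxide para to the benzylic carbon should expel the carboxylate, as in the base-opening of phenolphthalein, and NaBH4 should reduce the resulting quinone methide by 1,6-hydride addition. Acidification then gives acid 12, where the route is rejoined; step 8 is no longer needed.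

Step 9. The para-hydroxybenzylic C–O bond may be over-reduced through a quinone methide-type borate, or the reduction may stay incomplete because the four phenols consume borane and the polyborate precipitates. The fallback sets out from acid 12 and masks the phenols. Ac2O/pyridine followed by aqueous work-up (which hydrolyses the mixed anhydride) should give 4,5-diacetoxy-3-bromo-2-(3,4-diacetoxy-5-bromobenzyl)benzoic acid F4. BH3·THF at 0 °C should reduce the acid selectively in the presence of the aryl acetates to [4,5-diacetoxy-3-bromo-2-(3,4-diacetoxy-5-bromobenzyl)phenyl]methanol F5. Catalytic K2CO3 in degassed MeOH at 0 °C should then remove the acetates and give target 13.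

**Further compounds**

F1 | step 6 | chloromagnesium [2-bromo-6-(chloromagnesio)-3,4-dimethoxyphenyl](3-bromo-4,5-dimethoxyphenyl)methanolate | COc1cc([Mg]Cl)c(C(O[Mg]Cl)c2cc(Br)c(OC)c(OC)c2)c(Br)c1OC
F2 | step 6 | 3-bromo-2-[(3-bromo-4,5-dimethoxyphenyl)(hydroxy)methyl]-4,5-dimethoxybenzoic acid (racemic) | COc1cc(C(=O)O)c(C(O)c2cc(Br)c(OC)c(OC)c2)c(Br)c1OC
F3 | step 7 | 4-bromo-3-(3-bromo-4,5-dihydroxyphenyl)-5,6-dihydroxyisobenzofuran-1(3H)-one (racemic) | Oc1cc2c(c(Br)c1O)C(c1cc(Br)c(O)c(O)c1)OC2=O
F4 | step 9 | 4,5-diacetoxy-3-bromo-2-(3,4-diacetoxy-5-bromobenzyl)benzoic acid | CC(=O)Oc1cc(C(=O)O)c(Cc2cc(Br)c(OC(C)=O)c(OC(C)=O)c2)c(Br)c1OC(C)=O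
F5 | step 9 | [4,5-diacetoxy-3-bromo-2-(3,4-diacetoxy-5-bromobenzyl)phenyl]methanol | CC(=O)Oc1cc(CO)c(Cc2cc(Br)c(OC(C)=O)c(OC(C)=O)c2)c(Br)c1OC(C)=O
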